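## Retrosynthetic overview
1. The side chain is built last on a 9-formyl keto lactone. A vinyl ketone Mukaiyama aldol, a chelate-controlled MeMgBr addition and an exo-face reduction of the ring ketone complete the target.
2. The bridged δ-lactone comes from an intramolecular oxa-Michael addition of an acetic acid arm to a tetrasubstituted cyclohexene carbaldehyde. This closure fixes three ring centres under thermodynamic control.
3. The enal comes from carbonylation of a vinyl triflate, which comes from conjugate reduction of an enone.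
4. Key disconnection: the CMe2–CH bond of the 1,4-dicarbonyl unit. An isobutyrate enolate adds to a quinone monoketal, whose β-carbon is the α-carbon of the masked ketone (an enolonium equivalent). The resulting enolate is alkylated with bromoacetate to give the quaternary centre.
5. Ring order: the carbocycle is carried in from 2,6-dimethylphenol by dearomatisation and is never built. The lactone is the only ring formed, in step 5.

Assumption: the (1R,2R)-diether ligand gives the sense of induction drawn in step 2. If it gives the opposite sense, its (1S,2S)-enantiomer is used.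

## Route

Step 1
Reactants: 1 2,6-dimethylphenol
Product: 2 4,4-dimethoxy-2,6-dimethylcyclohexa-2,5-dien-1-one
Conditions: PhI(OAc)2 (2.1 equiv), MeOH, 0 °C to rt
Reagents that add atoms: methanol (CO)
Why: Hypervalent-iodine oxidative dearomatisation of a phenol, run twice at the free para carbon (methoxylation, then ketal formation); the two ortho methyl groups block other sites and no stereocentre is formed.

Step 2
Reactants: 2 4,4-dimethoxy-2,6-dimethylcyclohexa-2,5-dien-1-one; 3 tert-butyl 2-methylpropanoate; 4 tert-butyl 2-bromoacetate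
Product: 7 tert-butyl 2-[(1S,6R)-6-(2-tert-butoxy-2-oxoethyl)-2,2-dimethoxy-4,6-dimethyl-5-oxocyclohex-3-en-1-yl]-2-methylpropanoate, via lithium ester enolate 5 (not isolated), via adduct dienolate 6 (not isolated)
Conditions: 3, LiN(i-Pr)2 (1.05 equiv), (1R,2R)-1,2-dimethoxy-1,2-diphenylethane (1.2 equiv), toluene, −78 °C; 2, −78 °C; then 4, DMPU, −78 to −30 °C
Reagents that add atoms: none
Why: Proposed new method: the β-carbon of the quinone monoketal is the α-carbon of the masked 4-ketone yet is electrophilic through vinylogy with C1=O, so it acts as an enolonium (α-keto cation) equivalent and accepts the isobutyrate enolate, joining two α-carbonyl carbons that are both normally nucleophilic into the 1,4-dicarbonyl unit while the neighbouring ring carbon is still flat; 1,2-attack is blocked by the two flanking methyl groups, the ketone dienolate formed is about five pKa units more stable than the ester enolate, the diether–lithium complex picks one of the two enantiotopic faces of a β-carbon (sets C1 of 7), and bromoacetate then enters anti to the new tert-alkyl group (sets the quaternary C6 and rules out rearomatisation); the closest known reaction types are the chiral-diether-mediated asymmetric Michael addition of lithium ester enolates and the Michael addition–enolate alkylation of quinone monoketals.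

Step 3
Reactants: 7 tert-butyl 2-[(1S,6R)-6-(2-tert-butoxy-2-oxoethyl)-2,2-dimethoxy-4,6-dimethyl-5-oxocyclohex-3-en-1-yl]-2-methylpropanoate
Product: 9 tert-butyl 2-[(1S,2R)-2-(2-tert-butoxy-2-oxoethyl)-6,6-dimethoxy-2,4-dimethyl-3-(trifluoromethylsulfonyloxy)cyclohex-3-en-1-yl]-2-methylpropanoate, via lithium enolate 8 (not isolated)
Conditions: LiBH(s-Bu)3, THF, −78 °C; then N-(5-chloropyridin-2-yl)bis(trifluoromethanesulfonimide), −78 to 0 °C
Reagents that add atoms: N-(5-chloropyridin-2-yl)bis(trifluoromethanesulfonimide) (FC(F)(F)S(=O)(=O)N(c1ccc(Cl)cn1)S(=O)(=O)C(F)(F)F)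
Why: Conjugate hydride reduction of the enone, whose 1,2-path is blocked by the quaternary and the methyl-bearing α-carbons, gives the tetrasubstituted enolate regiospecifically and O-triflation traps it (reductive enol triflate synthesis); no stereocentre changes.

Step 4
Reactants: 9 tert-butyl 2-[(1S,2R)-2-(2-tert-butoxy-2-oxoethyl)-6,6-dimethoxy-2,4-dimethyl-3-(trifluoromethylsulfonyloxy)cyclohex-3-en-1-yl]-2-methylpropanoate
Product: 10 tert-butyl 2-[(1S,2R)-2-(2-tert-butoxy-2-oxoethyl)-3-formyl-6,6-dimethoxy-2,4-dimethylcyclohex-3-en-1-yl]-2-methylpropanoate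
Conditions: Pd(OAc)2 (5 mol %), 1,3-bis(diphenylphosphino)propane, CO (1 atm), Et3SiH, Et3N, DMF, 60 °C
Reagents that add atoms: carbon monoxide ([C-]#[O+])
Why: Palladium-catalysed carbonylative reduction (formylation) of a vinyl triflate: oxidative addition to zerovalent palladium, CO insertion and hydride transfer from the silane replace the former phenol oxygen by the formyl carbon; the stereocentres are untouched.

Step 5
Reactants: 10 tert-butyl 2-[(1S,2R)-2-(2-tert-butoxy-2-oxoethyl)-3-formyl-6,6-dimethoxy-2,4-dimethylcyclohex-3-en-1-yl]-2-methylpropanoate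
Product: 13 2-[(1S,5S,6R,9R)-9-formyl-1,5-dimethyl-3,7-dioxo-2-oxabicyclo[3.3.1]nonan-6-yl]-2-methylpropanoic acid, via trans keto enal diacid 11 (not isolated), via cis keto enal diacid 12 (not isolated)
Conditions: CF3CO2H–CH2Cl2 (1:2), 0 °C to rt; then H2O, rt
Reagents that add atoms: water (O)
Why: Acidolysis frees both acids and the ketone (tert-butyl ester and ketal cleavage), the centre next to the ketone then epimerises through its enol or enol ether with protonation anti to the pseudo-axial acetic acid arm, and only the cis isomer 12 can hold the arm axial for the reversible intramolecular oxa-Michael addition to the enal, whose trans-diaxial course (oxygen at C1 from the face of the arm, proton at C9 from the other face) leaves the formyl and tert-alkyl groups equatorial on the carbocycle, the thermodynamic minimum that fixes C1, C6 and C9 relative to the quaternary C5.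

Step 6
Reactants: 13 2-[(1S,5S,6R,9R)-9-formyl-1,5-dimethyl-3,7-dioxo-2-oxabicyclo[3.3.1]nonan-6-yl]-2-methylpropanoic acid; 14 2-(trimethylsilyloxy)buta-1,3-diene
Product: 17 2-[(1S,5S,6R,9S)-9-[(1S)-1-hydroxy-3-oxopent-4-en-1-yl]-1,5-dimethyl-3,7-dioxo-2-oxabicyclo[3.3.1]nonan-6-yl]-2-methylpropanoic acid, via silyl ester 15 (not isolated), via bis-silyl aldol adduct 16 (not isolated)
Conditions: N,O-bis(trimethylsilyl)acetamide, CH2Cl2, 0 °C; 14, (CF3SO2)2NH (3 mol %), −78 °C; then citric acid, MeOH–H2O, 0 °C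
Reagents that add atoms: none
Why: Base-free Mukaiyama aldol addition through an open transition state: with the formyl hydrogen turned inward over the lactone, the enol silane attacks anti to the C9–C1 bond, the better σ* acceptor because C1 carries the acyloxy oxygen (Felkin–Anh), which gives the (1S)-carbinol; silyl transfer masks that carbinol until work-up and the hindered ring ketone does not compete.

Step 7
Reactants: 17 2-[(1S,5S,6R,9S)-9-[(1S)-1-hydroxy-3-oxopent-4-en-1-yl]-1,5-dimethyl-3,7-dioxo-2-oxabicyclo[3.3.1]nonan-6-yl]-2-methylpropanoic acid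
Product: 18 2-[(1S,5S,6R,9S)-9-[(1S,3R)-1,3-dihydroxy-3-methylpent-4-en-1-yl]-1,5-dimethyl-3,7-dioxo-2-oxabicyclo[3.3.1]nonan-6-yl]-2-methylpropanoic acid
Conditions: MeMgBr (3.1 equiv), CH2Cl2–Et2O, −78 °C; pH 5 buffer
Reagents that add atoms: methylmagnesium bromide (C[Mg]Br)
Why: Chelation-controlled Grignard 1,2-addition (Cram chelate, 1,3-induction): the magnesium alkoxide of the carbinol binds the enone oxygen in a six-membered chelate with the bicyclic residue equatorial, and external MeMgBr attacks the face anti to that residue, so vinyl ends cis to it on the chelate, which is the syn-1,3-diol with the (3R) centre; at −78 °C the activated vinyl ketone reacts before the hindered ring ketone, the lactone or enolisation can interfere.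

Step 8
Reactants: 18 2-[(1S,5S,6R,9S)-9-[(1S,3R)-1,3-dihydroxy-3-methylpent-4-en-1-yl]-1,5-dimethyl-3,7-dioxo-2-oxabicyclo[3.3.1]nonan-6-yl]-2-methylpropanoic acid
Product: 19 2-[(1S,5R,6R,7R,9S)-9-[(1S,3R)-1,3-dihydroxy-3-methylpent-4-en-1-yl]-7-hydroxy-1,5-dimethyl-3-oxo-2-oxabicyclo[3.3.1]nonan-6-yl]-2-methylpropanoic acid
Conditions: NaBH4, CeCl3·7H2O, MeOH, −40 °C; cold pH 5 buffer
Reagents that add atoms: none
Why: Luche-type borohydride reduction: the endo face of the 7-ketone is covered by the lactone bridge, so hydride enters from the exo face and gives the endo (7R) alcohol; the near-neutral cold medium avoids β-elimination and acyl migration, the acid reacts as its carboxylate and so cannot lactonise, and the cold pH 5 work-up delivers the free hydroxy acid.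

## Compound list
1 | 2,6-dimethylphenol | Cc1cccc(C)c1O | starting material
2 | 4,4-dimethoxy-2,6-dimethylcyclohexa-2,5-dien-1-one | COC1(OC)C=C(C)C(=O)C(C)=C1 | intermediate
3 | tert-butyl 2-methylpropanoate | CC(C)C(=O)OC(C)(C)C | starting material
4 | tert-butyl 2-bromoacetate | BrCC(=O)OC(C)(C)C | starting material
5 | lithium 1-tert-butoxy-2-methylprop-1-en-1-olate | CC(C)=C(O[Li])OC(C)(C)C | intermediate
6 | lithium (3S)-3-(1-tert-butoxy-2-methyl-1-oxopropan-2-yl)-4,4-dimethoxy-2,6-dimethylcyclohexa-1,5-dien-1-olate | [Li]OC1=C(C)[C@@H](C(C)(C)C(=O)OC(C)(C)C)C(OC)(OC)C=C1C | intermediate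
7 | tert-butyl 2-[(1S,6R)-6-(2-tert-butoxy-2-oxoethyl)-2,2-dimethoxy-4,6-dimethyl-5-oxocyclohex-3-en-1-yl]-2-methylpropanoate | O=C1C(C)=CC(OC)(OC)[C@H](C(C)(C)C(=O)OC(C)(C)C)[C@@]1(C)CC(=O)OC(C)(C)C | intermediate
8 | lithium (5S,6R)-6-(2-tert-butoxy-2-oxoethyl)-5-(1-tert-butoxy-2-methyl-1-oxopropan-2-yl)-4,4-dimethoxy-2,6-dimethylcyclohex-1-en-1-olate | [Li]OC1=C(C)CC(OC)(OC)[C@H](C(C)(C)C(=O)OC(C)(C)C)[C@@]1(C)CC(=O)OC(C)(C)C | intermediate
9 | tert-butyl 2-[(1S,2R)-2-(2-tert-butoxy-2-oxoethyl)-6,6-dimethoxy-2,4-dimethyl-3-(trifluoromethylsulfonyloxy)cyclohex-3-en-1-yl]-2-methylpropanoate | FC(F)(F)S(=O)(=O)OC1=C(C)CC(OC)(OC)[C@H](C(C)(C)C(=O)OC(C)(C)C)[C@@]1(C)CC(=O)OC(C)(C)C | intermediate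
10 | tert-butyl 2-[(1S,2R)-2-(2-tert-butoxy-2-oxoethyl)-3-formyl-6,6-dimethoxy-2,4-dimethylcyclohex-3-en-1-yl]-2-methylpropanoate | O=CC1=C(C)CC(OC)(OC)[C@H](C(C)(C)C(=O)OC(C)(C)C)[C@@]1(C)CC(=O)OC(C)(C)C | intermediate
11 | 2-[(1S,2R)-2-(carboxymethyl)-3-formyl-2,4-dimethyl-6-oxocyclohex-3-en-1-yl]-2-methylpropanoic acid | O=CC1=C(C)CC(=O)[C@H](C(C)(C)C(=O)O)[C@@]1(C)CC(=O)O | intermediate
12 | 2-[(1R,2R)-2-(carboxymethyl)-3-formyl-2,4-dimethyl-6-oxocyclohex-3-en-1-yl]-2-methylpropanoic acid | O=CC1=C(C)CC(=O)[C@@H](C(C)(C)C(=O)O)[C@@]1(C)CC(=O)O | intermediate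
13 | 2-[(1S,5S,6R,9R)-9-formyl-1,5-dimethyl-3,7-dioxo-2-oxabicyclo[3.3.1]nonan-6-yl]-2-methylpropanoic acid | O=C[C@@H]1[C@]2(C)CC(=O)O[C@@]1(C)CC(=O)[C@H]2C(C)(C)C(=O)O | intermediate
14 | 2-(trimethylsilyloxy)buta-1,3-diene | C=CC(=C)O[Si](C)(C)C | starting material
15 | trimethylsilyl 2-[(1S,5S,6R,9R)-9-formyl-1,5-dimethyl-3,7-dioxo-2-oxabicyclo[3.3.1]nonan-6-yl]-2-methylpropanoate | O=C[C@@H]1[C@]2(C)CC(=O)O[C@@]1(C)CC(=O)[C@H]2C(C)(C)C(=O)O[Si](C)(C)C | intermediate
16 | trimethylsilyl 2-[(1S,5S,6R,9S)-1,5-dimethyl-3,7-dioxo-9-[(1S)-3-oxo-1-(trimethylsilyloxy)pent-4-en-1-yl]-2-oxabicyclo[3.3.1]nonan-6-yl]-2-methylpropanoate | C=CC(=O)C[C@H](O[Si](C)(C)C)[C@@H]1[C@]2(C)CC(=O)O[C@@]1(C)CC(=O)[C@H]2C(C)(C)C(=O)O[Si](C)(C)C | intermediate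
17 | 2-[(1S,5S,6R,9S)-9-[(1S)-1-hydroxy-3-oxopent-4-en-1-yl]-1,5-dimethyl-3,7-dioxo-2-oxabicyclo[3.3.1]nonan-6-yl]-2-methylpropanoic acid | C=CC(=O)C[C@H](O)[C@@H]1[C@]2(C)CC(=O)O[C@@]1(C)CC(=O)[C@H]2C(C)(C)C(=O)O | intermediate
18 | 2-[(1S,5S,6R,9S)-9-[(1S,3R)-1,3-dihydroxy-3-methylpent-4-en-1-yl]-1,5-dimethyl-3,7-dioxo-2-oxabicyclo[3.3.1]nonan-6-yl]-2-methylpropanoic acid | C=C[C@](C)(O)C[C@H](O)[C@@H]1[C@]2(C)CC(=O)O[C@@]1(C)CC(=O)[C@H]2C(C)(C)C(=O)O | intermediate
19 | 2-[(1S,5R,6R,7R,9S)-9-[(1S,3R)-1,3-dihydroxy-3-methylpent-4-en-1-yl]-7-hydroxy-1,5-dimethyl-3-oxo-2-oxabicyclo[3.3.1]nonan-6-yl]-2-methylpropanoic acid | C=C[C@](C)(O)C[C@H](O)[C@@H]1[C@]2(C)CC(=O)O[C@@]1(C)C[C@@H](O)[C@H]2C(C)(C)C(=O)O | target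

## Step count and weak points
Total step count: 8. Longest linear sequence: 8.

**Step 2.** The tertiary enolate may transfer an electron to the dienone, which leads to rearomatisation, or the ligand may give low selectivity.
- The fallback sets out from 2 and comes back at 7. It replaces the external ligand by a covalent C2-symmetric auxiliary.
- Ketal exchange of 2 with threo-1,2-diphenylethane-1,2-diol (using the enantiomer that leads to 7; pyridinium tosylate, benzene, methanol distilled off) gives 7,9-dimethyl-trans-2,3-diphenyl-1,4-dioxaspiro[4.5]deca-6,9-dien-8-one F1. In F1 the two faces of each β-carbon are diastereotopic and one is shielded by a phenyl group.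
- Ligand-free addition of 5 followed by alkylation with 4 then gives tert-butyl 2-[(6S,7R)-7-(2-tert-butoxy-2-oxoethyl)-7,9-dimethyl-8-oxo-trans-2,3-diphenyl-1,4-dioxaspiro[4.5]dec-9-en-6-yl]-2-methylpropanoate F2, which can be purified as a single diastereomer.
- HC(OMe)3, MeOH and TsOH exchange the auxiliary for the dimethyl ketal to give 7.

**Step 5.** The conjugate-addition equilibrium may not favour the closed lactone.
- The fallback sets out from 10 and comes back at 13. It makes the tertiary C–O bond irreversibly before the ring is closed.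
- Alkaline H2O2 (NaOH, MeOH, 0 °C) attacks the enal anti to the axial ring methyl group, on the face of the acetate arm. This gives tert-butyl 2-[(1R,2R,3S,6S)-2-(2-tert-butoxy-2-oxoethyl)-1-formyl-4,4-dimethoxy-2,6-dimethyl-7-oxabicyclo[4.1.0]heptan-3-yl]-2-methylpropanoate F3.
- SmI2 (THF–MeOH, −90 °C) cleaves the C–O bond next to the formyl group to give tert-butyl 2-[(1S,2S,3R,4S)-2-(2-tert-butoxy-2-oxoethyl)-3-formyl-4-hydroxy-6,6-dimethoxy-2,4-dimethylcyclohexyl]-2-methylpropanoate F4.
- CF3CO2H and then water remove the protecting groups. The hydroxy acid closes by esterification while the centre next to the ketone epimerises, giving 13.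

**Step 7.** The hydroxy vinyl ketone is fragile, and the chelate may give poor selectivity at the tertiary carbinol.
- The fallback sets out from 13 and comes back at 18. It exchanges the roles of the two carbon groups and uses internal instead of external delivery.
- The aldol of step 6 is run with 2-(trimethylsilyloxy)propene. It gives the robust methyl ketone 2-[(1S,5S,6R,9S)-9-[(1S)-1-hydroxy-3-oxobutyl]-1,5-dimethyl-3,7-dioxo-2-oxabicyclo[3.3.1]nonan-6-yl]-2-methylpropanoic acid F5.
- CH2=CHTi(O-i-Pr)3 (from CH2=CHMgBr and ClTi(O-i-Pr)3) exchanges an alkoxide for the carbinol oxygen and hands over vinyl within the six-membered chelate.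
- Internal delivery gives the diol that is anti when methyl is read as the chain, which is the same (3R) centre as in 18.

## Further compounds
F1 | step 2 | 7,9-dimethyl-trans-2,3-diphenyl-1,4-dioxaspiro[4.5]deca-6,9-dien-8-one (single enantiomer; configuration of the auxiliary not encoded in the SMILES of F1 and F2) | O=C1C(C)=CC2(OC(c3ccccc3)C(c3ccccc3)O2)C=C1C
F2 | step 2 | tert-butyl 2-[(6S,7R)-7-(2-tert-butoxy-2-oxoethyl)-7,9-dimethyl-8-oxo-trans-2,3-diphenyl-1,4-dioxaspiro[4.5]dec-9-en-6-yl]-2-methylpropanoate | O=C1C(C)=CC2(OC(c3ccccc3)C(c3ccccc3)O2)[C@H](C(C)(C)C(=O)OC(C)(C)C)[C@@]1(C)CC(=O)OC(C)(C)C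
F3 | step 5 | tert-butyl 2-[(1R,2R,3S,6S)-2-(2-tert-butoxy-2-oxoethyl)-1-formyl-4,4-dimethoxy-2,6-dimethyl-7-oxabicyclo[4.1.0]heptan-3-yl]-2-methylpropanoate | O=C[C@]12O[C@@]1(C)CC(OC)(OC)[C@H](C(C)(C)C(=O)OC(C)(C)C)[C@@]2(C)CC(=O)OC(C)(C)C
F4 | step 5 | tert-butyl 2-[(1S,2S,3R,4S)-2-(2-tert-butoxy-2-oxoethyl)-3-formyl-4-hydroxy-6,6-dimethoxy-2,4-dimethylcyclohexyl]-2-methylpropanoate | O=C[C@H]1[C@@](C)(O)CC(OC)(OC)[C@H](C(C)(C)C(=O)OC(C)(C)C)[C@@]1(C)CC(=O)OC(C)(C)C
F5 | step 7 | 2-[(1S,5S,6R,9S)-9-[(1S)-1-hydroxy-3-oxobutyl]-1,5-dimethyl-3,7-dioxo-2-oxabicyclo[3.3.1]nonan-6-yl]-2-methylpropanoic acid | CC(=O)C[C@H](O)[C@@H]1[C@]2(C)CC(=O)O[C@@]1(C)CC(=O)[C@H]2C(C)(C)C(=O)O
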